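**Retrosynthetic overview**
1. The target is a cis-(2R,3S)-2,3-dihydro-4H-furo[3,2-c]pyran-4-one. The last disconnection is C2–C3: an enantioselective 1,5-C–H insertion of a rhodium carbene at C3 into the benzylic C–H of a 4-O-benzyl ether of pyranone B. It closes the dihydrofuran (C3, C3a, C7a, O1, C2) last and sets both stereocentres from an achiral precursor.
2. Enabling feature: C3 sits between C6 of pyranone A and C3 (= C3a) of pyranone B, and C2 is a benzylic carbon on O1, the C4 enol oxygen (C7a–O1) of pyranone B next to C3a. The carbene carbon and the benzylic C–H are therefore 1,5-related, and the CH2 that precedes the carbene is acidic (ε-carbon of the ring-A dienoate), which allows diazo transfer.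
3. The diazo precursor comes from diazo transfer onto the 4-O-benzyl ether, made by Mitsunobu benzylation of a bis(pyranonyl)methane, which comes from three-component reductive alkylation of pyranone B with the pyranone-A 6-carbaldehyde.
4. Ring order: both catechol rings and pyranone ring A are bought; pyranone ring B is made by acylketene cyclisation (step 4); the dihydrofuran is closed last (step 11); one global desilylation follows.

Key step: step 11

Remark: the SMILES puts the C2 aryl group and the C3 pyranonyl group on the same face, so the target is taken as the cis-(2R,3S) isomer (kinetic, not the thermodynamic trans arrangement); the ring is therefore closed under neutral kinetic control and kept away from base and strong acid afterwards (TBS = tert-butyldimethylsilyl, TBSO = tert-butyldimethylsilyloxy).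

**Step 1**
Reactants: 1 3,4-dihydroxybenzaldehyde
Product: 2 3,4-bis(tert-butyldimethylsilyloxy)benzaldehyde
Conditions: TBSCl, imidazole, DMF, 0 °C to rt
Reagents that add atoms: tert-butyldimethylsilyl chloride, CC(C)(C)[Si](C)(C)Cl
Why: Standard silyl ether formation on both phenols leaves the aldehyde untouched and gives a protecting group that fluoride removes at the end.

**Step 2**
Reactants: 2 3,4-bis(tert-butyldimethylsilyloxy)benzaldehyde; 3 2,2,6-trimethyl-4H-1,3-dioxin-4-one
Product: 4 6-{2-[3,4-bis(TBSO)phenyl]-2-hydroxyethyl}-2,2-dimethyl-4H-1,3-dioxin-4-one (racemic)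
Conditions: LDA, THF, −78 °C; then 2; aq. NH4Cl
Reagents that add atoms: none
Why: The lithium dienolate of the dioxinone adds through its exocyclic carbon to the aldehyde (vinylogous aldol addition), and the racemic carbinol centre is removed in step 3.

**Step 3**
Reactants: 4 6-{2-[3,4-bis(TBSO)phenyl]-2-hydroxyethyl}-2,2-dimethyl-4H-1,3-dioxin-4-one
Product: 5 6-{2-[3,4-bis(TBSO)phenyl]-2-oxoethyl}-2,2-dimethyl-4H-1,3-dioxin-4-one
Conditions: Dess–Martin periodinane, NaHCO3, CH2Cl2, 0 °C to rt
Reagents that add atoms: none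
Why: Buffered Dess–Martin oxidation of the secondary benzylic alcohol to the aryl ketone is compatible with aryl silyl ethers and the dioxinone.

**Step 4**
Reactants: 5 6-{2-[3,4-bis(TBSO)phenyl]-2-oxoethyl}-2,2-dimethyl-4H-1,3-dioxin-4-one
Product: 7 6-[3,4-bis(TBSO)phenyl]-4-hydroxy-2H-pyran-2-one (pyranone B), via acylketene 6 (not isolated)
Conditions: toluene, 110 °C, dilute
Reagents that add atoms: none
Why: Thermal retro-[4+2] of the dioxinone releases acetone and an acylketene whose enolised aryl ketone oxygen adds to the ketene carbon, the established dioxinone thermolysis route to 6-aryl-4-hydroxy-2-pyranones, which closes pyranone ring B under neutral conditions.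

**Step 5**
Reactants: 2 3,4-bis(tert-butyldimethylsilyloxy)benzaldehyde
Product: 8 [3,4-bis(TBSO)phenyl]methanol
Conditions: NaBH4, MeOH/THF, 0 °C
Reagents that add atoms: none
Why: Borohydride reduction of the aldehyde gives the benzylic alcohol that will supply C2 and its aryl group.

**Step 6**
Reactants: 9 4-hydroxy-6-methyl-2H-pyran-2-one
Product: 10 6-methyl-4-[2-(trimethylsilyl)ethoxy]-2H-pyran-2-one
Conditions: Me3SiCH2CH2OH, PPh3, DIAD, THF, 0 °C to rt
Reagents that add atoms: 2-(trimethylsilyl)ethanol, C[Si](C)(C)CCO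
Why: Mitsunobu O-alkylation of the acidic 4-hydroxy-2-pyranone at O4 gives a vinylogous 2-(trimethylsilyl)ethyl ester that fluoride cleaves without releasing formaldehyde.

**Step 7**
Reactants: 10 6-methyl-4-[2-(trimethylsilyl)ethoxy]-2H-pyran-2-one
Product: 11 2-oxo-4-[2-(trimethylsilyl)ethoxy]-2H-pyran-6-carbaldehyde
Conditions: SeO2, 1,4-dioxane, 160 °C, sealed tube
Reagents that add atoms: selenium dioxide, O=[Se]=O
Why: Riley oxidation of the 6-methyl group, activated as the ε-position of the ring dienoate, is the known route from 4-alkoxy-6-methyl-2-pyranones to the 6-carbaldehydes.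

**Step 8**
Reactants: 7 6-[3,4-bis(TBSO)phenyl]-4-hydroxy-2H-pyran-2-one; 11 2-oxo-4-[2-(trimethylsilyl)ethoxy]-2H-pyran-6-carbaldehyde
Product: 13 6-[3,4-bis(TBSO)phenyl]-4-hydroxy-3-({2-oxo-4-[2-(trimethylsilyl)ethoxy]-2H-pyran-6-yl}methyl)-2H-pyran-2-one, via Knoevenagel adduct 12 (not isolated)
Conditions: Hantzsch ester (diethyl 2,6-dimethyl-1,4-dihydropyridine-3,5-dicarboxylate), L-proline (20 mol %), CH2Cl2, rt
Reagents that add atoms: none
Why: In this organocatalytic three-component reductive alkylation, proline-mediated Knoevenagel condensation at C3 of the 4-hydroxypyranone gives an alkylidene pyran-2,4-dione that is reduced at once by conjugate hydride transfer from the Hantzsch ester, before a second pyranone can add.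

**Step 9**
Reactants: 13 6-[3,4-bis(TBSO)phenyl]-4-hydroxy-3-({2-oxo-4-[2-(trimethylsilyl)ethoxy]-2H-pyran-6-yl}methyl)-2H-pyran-2-one; 8 [3,4-bis(TBSO)phenyl]methanol
Product: 14 4-{[3,4-bis(TBSO)phenyl]methoxy}-6-[3,4-bis(TBSO)phenyl]-3-({2-oxo-4-[2-(trimethylsilyl)ethoxy]-2H-pyran-6-yl}methyl)-2H-pyran-2-one
Conditions: PPh3, DIAD, THF, 0 °C
Reagents that add atoms: none
Why: Mitsunobu alkylation of the acidic 4-hydroxyl with the primary benzylic alcohol forms the O1–C2 bond as a 4-benzyloxy-2-pyranone (the usual O4 selectivity of 4-hydroxy-2-pyranones, with C3 blocked), under neutral conditions that spare the silyl groups.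

**Step 10**
Reactants: 14 4-{[3,4-bis(TBSO)phenyl]methoxy}-6-[3,4-bis(TBSO)phenyl]-3-({2-oxo-4-[2-(trimethylsilyl)ethoxy]-2H-pyran-6-yl}methyl)-2H-pyran-2-one
Product: 15 4-{[3,4-bis(TBSO)phenyl]methoxy}-6-[3,4-bis(TBSO)phenyl]-3-(diazo{2-oxo-4-[2-(trimethylsilyl)ethoxy]-2H-pyran-6-yl}methyl)-2H-pyran-2-one
Conditions: p-ABSA, DBU, anhydrous MeCN, 0 °C, dark; short silica pad, used at once
Reagents that add atoms: 4-acetamidobenzenesulfonyl azide (p-ABSA), CC(=O)Nc1ccc(S(=O)(=O)N=[N+]=[N-])cc1
Why: Regitz diazo transfer should work because the bridging CH2 is the ε-carbon of the ring-A dienoate and carries a second electron-poor ring, which places it in the acidity range of arylacetates and fluorene that undergo this reaction, and the extended enolate reacts at the exocyclic carbon so both pyranone rings stay intact.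

**Step 11**
Reactants: 15 4-{[3,4-bis(TBSO)phenyl]methoxy}-6-[3,4-bis(TBSO)phenyl]-3-(diazo{2-oxo-4-[2-(trimethylsilyl)ethoxy]-2H-pyran-6-yl}methyl)-2H-pyran-2-one
Product: 16 (2R,3S)-2,6-bis[3,4-bis(TBSO)phenyl]-3-{2-oxo-4-[2-(trimethylsilyl)ethoxy]-2H-pyran-6-yl}-2,3-dihydro-4H-furo[3,2-c]pyran-4-one (cis)
Conditions: Rh2(S-PTAD)4 (1 mol %), CH2Cl2, 4 Å MS, −40 to 0 °C, slow addition of 15
Reagents that add atoms: none
Why: Rh2(S-PTAD)4 expels N2 from 15 and the rhodium carbene at the carbon between C3 of pyranone B and C6 of pyranone A inserts into one of the two enantiotopic benzylic C–H bonds of the neighbouring 4-O-benzyl ether in a concerted, asynchronous, hydride-transfer-like transition state, which forms the C2–C3 bond. The closest known reaction type is the chiral dirhodium-catalysed intramolecular 1,5-C–H insertion of (2-benzyloxyaryl)diazomethanes and (2-benzyloxyaryl)diazoacetates, which gives cis-2-aryl-2,3-dihydrobenzofurans enantioselectively. The dihydrofuran ring (O1, C2, C3, C3a, C7a) closes by this 1,5-insertion through a five-membered cyclic transition state, O1, C7a and C3a being in place beforehand. C2 is fixed by which benzylic hydrogen is replaced (retention at carbon) and C3 by the carbene face that takes up that hydrogen, both under control of the chiral carboxylate pocket, and the compact transition state that turns the C2 aryl and the C3 pyranonyl group to the same side should give the kinetic cis isomer; the sense of induction for this hetaryl carbene is assumed by analogy and must be checked on the first run, the antipodal catalyst being equally available. The step needs 1,5-insertion over carbene dimerisation, pyrazole formation and attack on the silyl ethers, and cis over trans, which the ortho arrangement of the carbene and an electron-rich α-oxy benzylic C–H bond, the lack of any α-hydrogen for a 1,2-shift, slow addition and low temperature should secure. Neutral aprotic conditions keep the acidic C3–H and the ionisable C2–O1 bond of the cis product from equilibrating to trans.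

**Step 12**
Reactants: 16 (2R,3S)-2,6-bis[3,4-bis(TBSO)phenyl]-3-{2-oxo-4-[2-(trimethylsilyl)ethoxy]-2H-pyran-6-yl}-2,3-dihydro-4H-furo[3,2-c]pyran-4-one
Product: 17 6-[(2R,3S)-2,6-bis(3,4-dihydroxyphenyl)-4-oxo-2,3-dihydro-4H-furo[3,2-c]pyran-3-yl]-4-hydroxy-2H-pyran-2-one
Conditions: TBAF/AcOH (1:1, excess), degassed THF, 0 °C to rt; work-up at pH 4–5, reversed-phase purification with 0.1 % formic acid
Reagents that add atoms: none
Why: Fluoride cleaves the four aryl silyl ethers and fragments the 2-(trimethylsilyl)ethyl vinylogous ester (β-elimination to ethene and Me3SiF), while the acetic acid buffer keeps the freed phenols protonated so that neither quinone-methide opening of the C2–O1 bond nor deprotonation at C3 should erode the cis-(2R,3S) configuration.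

**Compound list**
1 | 3,4-dihydroxybenzaldehyde | O=Cc1ccc(O)c(O)c1 | starting material
2 | 3,4-bis(tert-butyldimethylsilyloxy)benzaldehyde | O=Cc1ccc(O[Si](C)(C)C(C)(C)C)c(O[Si](C)(C)C(C)(C)C)c1 | intermediate
3 | 2,2,6-trimethyl-4H-1,3-dioxin-4-one | CC1=CC(=O)OC(C)(C)O1 | starting material
4 | 6-{2-[3,4-bis(TBSO)phenyl]-2-hydroxyethyl}-2,2-dimethyl-4H-1,3-dioxin-4-one (racemic) | OC(CC1=CC(=O)OC(C)(C)O1)c1ccc(O[Si](C)(C)C(C)(C)C)c(O[Si](C)(C)C(C)(C)C)c1 | intermediate
5 | 6-{2-[3,4-bis(TBSO)phenyl]-2-oxoethyl}-2,2-dimethyl-4H-1,3-dioxin-4-one | O=C(CC1=CC(=O)OC(C)(C)O1)c1ccc(O[Si](C)(C)C(C)(C)C)c(O[Si](C)(C)C(C)(C)C)c1 | intermediate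
6 | acylketene 5-[3,4-bis(TBSO)phenyl]pent-1-ene-1,3,5-trione (not isolated) | O=C=CC(=O)CC(=O)c1ccc(O[Si](C)(C)C(C)(C)C)c(O[Si](C)(C)C(C)(C)C)c1 | intermediate
7 | 6-[3,4-bis(TBSO)phenyl]-4-hydroxy-2H-pyran-2-one (pyranone B) | O=c1cc(O)cc(-c2ccc(O[Si](C)(C)C(C)(C)C)c(O[Si](C)(C)C(C)(C)C)c2)o1 | intermediate
8 | [3,4-bis(TBSO)phenyl]methanol | OCc1ccc(O[Si](C)(C)C(C)(C)C)c(O[Si](C)(C)C(C)(C)C)c1 | intermediate
9 | 4-hydroxy-6-methyl-2H-pyran-2-one | Cc1cc(O)cc(=O)o1 | starting material
10 | 6-methyl-4-[2-(trimethylsilyl)ethoxy]-2H-pyran-2-one | Cc1cc(OCC[Si](C)(C)C)cc(=O)o1 | intermediate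
11 | 2-oxo-4-[2-(trimethylsilyl)ethoxy]-2H-pyran-6-carbaldehyde | O=Cc1cc(OCC[Si](C)(C)C)cc(=O)o1 | intermediate
12 | Knoevenagel adduct 6-[3,4-bis(TBSO)phenyl]-3-({2-oxo-4-[2-(trimethylsilyl)ethoxy]-2H-pyran-6-yl}methylidene)-2H-pyran-2,4(3H)-dione (E/Z not defined, not isolated) | O=C1OC(-c2ccc(O[Si](C)(C)C(C)(C)C)c(O[Si](C)(C)C(C)(C)C)c2)=CC(=O)C1=Cc1cc(OCC[Si](C)(C)C)cc(=O)o1 | intermediate
13 | 6-[3,4-bis(TBSO)phenyl]-4-hydroxy-3-({2-oxo-4-[2-(trimethylsilyl)ethoxy]-2H-pyran-6-yl}methyl)-2H-pyran-2-one | O=c1oc(-c2ccc(O[Si](C)(C)C(C)(C)C)c(O[Si](C)(C)C(C)(C)C)c2)cc(O)c1Cc1cc(OCC[Si](C)(C)C)cc(=O)o1 | intermediate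
14 | 4-{[3,4-bis(TBSO)phenyl]methoxy}-6-[3,4-bis(TBSO)phenyl]-3-({2-oxo-4-[2-(trimethylsilyl)ethoxy]-2H-pyran-6-yl}methyl)-2H-pyran-2-one | O=c1oc(-c2ccc(O[Si](C)(C)C(C)(C)C)c(O[Si](C)(C)C(C)(C)C)c2)cc(OCc2ccc(O[Si](C)(C)C(C)(C)C)c(O[Si](C)(C)C(C)(C)C)c2)c1Cc1cc(OCC[Si](C)(C)C)cc(=O)o1 | intermediate
15 | 4-{[3,4-bis(TBSO)phenyl]methoxy}-6-[3,4-bis(TBSO)phenyl]-3-(diazo{2-oxo-4-[2-(trimethylsilyl)ethoxy]-2H-pyran-6-yl}methyl)-2H-pyran-2-one | O=c1oc(-c2ccc(O[Si](C)(C)C(C)(C)C)c(O[Si](C)(C)C(C)(C)C)c2)cc(OCc2ccc(O[Si](C)(C)C(C)(C)C)c(O[Si](C)(C)C(C)(C)C)c2)c1C(=[N+]=[N-])c1cc(OCC[Si](C)(C)C)cc(=O)o1 | intermediate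
16 | (2R,3S)-2,6-bis[3,4-bis(TBSO)phenyl]-3-{2-oxo-4-[2-(trimethylsilyl)ethoxy]-2H-pyran-6-yl}-2,3-dihydro-4H-furo[3,2-c]pyran-4-one (cis) | O=c1cc(OCC[Si](C)(C)C)cc([C@H]2c3c(cc(-c4ccc(O[Si](C)(C)C(C)(C)C)c(O[Si](C)(C)C(C)(C)C)c4)oc3=O)O[C@H]2c2ccc(O[Si](C)(C)C(C)(C)C)c(O[Si](C)(C)C(C)(C)C)c2)o1 | intermediate
17 | 6-[(2R,3S)-2,6-bis(3,4-dihydroxyphenyl)-4-oxo-2,3-dihydro-4H-furo[3,2-c]pyran-3-yl]-4-hydroxy-2H-pyran-2-one (CNP0224684.1) | O=c1cc(O)cc([C@H]2c3c(cc(-c4ccc(O)c(O)c4)oc3=O)O[C@H]2c2ccc(O)c(O)c2)o1 | target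

**Totals**
Total step count: 12. Longest linear sequence: 9 steps (1 → 2 → 4 → 5 → 7 → 13 → 14 → 15 → 16 → 17).

**Steps most likely to fail**

Step 11. The chiral dirhodium pocket may discriminate poorly between the two enantiotopic benzylic hydrogens, because the carbene carries two hetaryl groups of similar size. Fallback: starting from 15, the insertion is run with the achiral catalyst Rh2(esp)2 (CH2Cl2, 0 °C), which should give the cis product as a racemate of 16 and its (2S,3R)-enantiomer F1. The two are separated by preparative supercritical-fluid chromatography on a chiral stationary phase, and the route is rejoined at 16. Absolute configuration then comes from resolution instead of asymmetric catalysis.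

Step 10. Deprotonation of the bridging methylene by an amidine base may be slow or incomplete, the sulfonyl azide may attack ring carbons of the extended enolate, and the diazo group may cyclise onto an adjacent ring C=C during isolation. Fallback: starting from 14, the methylene is first activated by C-trifluoroacetylation (LiHMDS, THF, −78 °C, then 2,2,2-trifluoroethyl trifluoroacetate) to give the trifluoroacetyl derivative F2. Detrifluoroacetylative diazo transfer (MsN3, Et3N, one equivalent of water, MeCN, rt) should then deliver 15 under mild base, and the crude solution is taken on directly; the route is rejoined at 15.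

Step 12. The cis configuration may be lost if fluoride generates a phenoxide para to C2, which opens the C2–O1 bond to a p-quinone methide that recloses to trans, or if C3 is deprotonated. Fallback: starting from 16, desilylation is run in the presence of acetic anhydride (CsF, Ac2O, DMF, 0 °C) so that each oxygen is acetylated as it is freed, giving the pentaacetate F3, whose electron-poor aryl ring cannot open the ring. Neutral deacetylation (NH4OAc, MeOH/H2O, rt) should then release the phenols and the pyranone hydroxyl without a phenoxide, and the route is rejoined at 17.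

**Further compounds**
F1 | step 11 | (2S,3R)-2,6-bis[3,4-bis(TBSO)phenyl]-3-{2-oxo-4-[2-(trimethylsilyl)ethoxy]-2H-pyran-6-yl}-2,3-dihydro-4H-furo[3,2-c]pyran-4-one (enantiomer of 16) | O=c1cc(OCC[Si](C)(C)C)cc([C@@H]2c3c(cc(-c4ccc(O[Si](C)(C)C(C)(C)C)c(O[Si](C)(C)C(C)(C)C)c4)oc3=O)O[C@@H]2c2ccc(O[Si](C)(C)C(C)(C)C)c(O[Si](C)(C)C(C)(C)C)c2)o1
F2 | step 10 | 4-{[3,4-bis(TBSO)phenyl]methoxy}-6-[3,4-bis(TBSO)phenyl]-3-(3,3,3-trifluoro-2-oxo-1-{2-oxo-4-[2-(trimethylsilyl)ethoxy]-2H-pyran-6-yl}propyl)-2H-pyran-2-one (racemic) | O=c1oc(-c2ccc(O[Si](C)(C)C(C)(C)C)c(O[Si](C)(C)C(C)(C)C)c2)cc(OCc2ccc(O[Si](C)(C)C(C)(C)C)c(O[Si](C)(C)C(C)(C)C)c2)c1C(C(=O)C(F)(F)F)c1cc(OCC[Si](C)(C)C)cc(=O)o1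
F3 | step 12 | (2R,3S)-3-(4-acetoxy-2-oxo-2H-pyran-6-yl)-2,6-bis(3,4-diacetoxyphenyl)-2,3-dihydro-4H-furo[3,2-c]pyran-4-one | O=c1cc(OC(C)=O)cc([C@H]2c3c(cc(-c4ccc(OC(C)=O)c(OC(C)=O)c4)oc3=O)O[C@H]2c2ccc(OC(C)=O)c(OC(C)=O)c2)o1
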